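**Retrosynthetic overview**
1. Target 9 is cut at the C1′–O ester bond. The last step is an enantioselective Pd(II) C1′–H acyloxylation of the achiral alkylquinone 7 with 3-methylbut-2-enoic acid 8, which makes the ester and the (S) centre together.
2. 7 is cut at C2–C1′: Negishi coupling of bromoquinone 4 with homoprenylzinc bromide 6, made from bromide 5.
3. 4 comes from naphthazarin monomethyl ether 2 by bromine addition and dehydrobromination, which leaves Br next to the hydrogen-bonded carbonyl. 2 comes from naphthazarin 1 by mono-O-methylation.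
4. Ring order: no ring is built; the naphthoquinone bicycle is bought as 1 and only decorated.

Assumption: the stereocentre in the target SMILES is read as (S) (alkannin series); 1, 5 and 8 are taken as catalogue chemicals.

**Step 1**
Reactants: 1 naphthazarin (5,8-dihydroxynaphthalene-1,4-dione)
Product: 2 5-hydroxy-8-methoxynaphthalene-1,4-dione
Conditions: MeI (3 equiv), Ag2O (1.0 equiv), CHCl3, rt, dark, 16 h; stopped at the mono-ether, recovered 1 recycled
Reagents that add atoms: iodomethane, CI
Why: Ag2O-mediated O-methylation (Purdie/Williamson type) of a symmetric, tautomerically degenerate substrate gives the only possible mono-ether, and the remaining hydroxyl, now held in a juglone-type chelate, is methylated much more slowly.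

**Step 2**
Reactants: 2 5-hydroxy-8-methoxynaphthalene-1,4-dione
Product: 4 2-bromo-8-hydroxy-5-methoxynaphthalene-1,4-dione, via trans-2,3-dibromo-2,3-dihydro adduct 3 (not isolated)
Conditions: Br2 (1.05 equiv), AcOH, rt, 1 h; then NaOAc (1.5 equiv), 70 °C, 20 min
Reagents that add atoms: bromine, BrBr
Why: Bromine addition to the quinone C=C followed by E1cB dehydrobromination removes the more acidic proton next to the hydrogen-bonded carbonyl, so Br stays on the carbon flanking the C=O peri to OH (the outcome known for juglone to 3-bromojuglone), and the methoxy donor on the other carbonyl reinforces the bias.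

**Step 3**
Reactants: 4 2-bromo-8-hydroxy-5-methoxynaphthalene-1,4-dione, 5 5-bromo-2-methylpent-2-ene
Product: 7 8-hydroxy-5-methoxy-2-(4-methylpent-3-en-1-yl)naphthalene-1,4-dione, via homoprenylzinc bromide 6 (not isolated)
Conditions: 5, Zn dust (BrCH2CH2Br/TMSCl-activated), LiCl, THF, 50 °C; solution of 6 (1.5 equiv) added slowly to 4, Pd-PEPPSI-IPr (2 mol%), THF, 0 °C to rt; aq NH4Cl, air
Reagents that add atoms: none
Why: Negishi sp2–sp3 cross-coupling, in which oxidative addition into the vinylogous acyl bromide is fast and ipso-specific, the alkylzinc halide is too weak a nucleophile and reductant to attack the quinone carbonyls, and slow addition lets coupling outrun protonolysis by the chelated OH.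

**Step 4**
Reactants: 7 8-hydroxy-5-methoxy-2-(4-methylpent-3-en-1-yl)naphthalene-1,4-dione, 8 3-methylbut-2-enoic acid
Product: 9 (1S)-1-(8-hydroxy-5-methoxy-1,4-dioxo-1,4-dihydronaphthalen-2-yl)-4-methylpent-3-en-1-yl 3-methylbut-2-enoate
Conditions: Pd(TFA)2 (10 mol%), chiral aryl sulfoxide–oxazoline ligand L* [4-tert-butyl-2-(2-(p-tolylsulfinyl)phenyl)-4,5-dihydrooxazole, 12 mol%, the antipode that gives Si-face delivery, found by screening both], 8 (5 equiv), Cs2CO3 (10 mol%), 2,6-dimethyl-1,4-benzoquinone (1.5 equiv), 4 Å MS, toluene, 45 °C; neutral work-up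
Reagents that add atoms: none
Why: Proposed new method: Pd(II)-catalysed enantioselective γ-C(sp3)–H acyloxylation of an alkylquinone, in which carboxylate-assisted deprotonation of the doubly vinylogous C1′–H (γ to C4=O, the only acidic sp3 C–H in 7) gives a Pd(II) dienolate that is an acyl-substituted η3-allyl over C1′–C2–C3, the senecioate then attacks C1′ (the terminus that restores the quinone) on the Si face (C2 > C2′ > H) left open by the chiral ligand to form the C–O bond and the (S) centre, and the released Pd(0) is re-oxidised at once by the dimethylbenzoquinone so the allylic ester is not re-ionised; the trisubstituted prenyl and senecioyl alkenes lie outside the scope of Pd(II) allylic C–H cleavage; the closest known reaction types are Pd(II)/sulfoxide allylic C–H acyloxylation of terminal alkenes (with its asymmetric sulfoxide–oxazoline variants) and Pd-enolate formation in ketone dehydrogenation, neither of which has been shown on a quinone-conjugated C–H bond.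

**Compound list**
1 | naphthazarin (5,8-dihydroxynaphthalene-1,4-dione) | O=C1C=CC(=O)c2c(O)ccc(O)c12 | starting material
2 | 5-hydroxy-8-methoxynaphthalene-1,4-dione | COc1ccc(O)c2c1C(=O)C=CC2=O | intermediate
3 | (2RS,3RS)-2,3-dibromo-5-hydroxy-8-methoxy-2,3-dihydronaphthalene-1,4-dione (trans, racemic; one enantiomer drawn) | COc1ccc(O)c2c1C(=O)[C@@H](Br)[C@H](Br)C2=O | intermediate
4 | 2-bromo-8-hydroxy-5-methoxynaphthalene-1,4-dione | COc1ccc(O)c2c1C(=O)C=C(Br)C2=O | intermediate
5 | 5-bromo-2-methylpent-2-ene | CC(C)=CCCBr | starting material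
6 | (4-methylpent-3-en-1-yl)zinc bromide | CC(C)=CCC[Zn]Br | intermediate
7 | 8-hydroxy-5-methoxy-2-(4-methylpent-3-en-1-yl)naphthalene-1,4-dione | COc1ccc(O)c2c1C(=O)C=C(CCC=C(C)C)C2=O | intermediate
8 | 3-methylbut-2-enoic acid | CC(C)=CC(=O)O | starting material
9 | (1S)-1-(8-hydroxy-5-methoxy-1,4-dioxo-1,4-dihydronaphthalen-2-yl)-4-methylpent-3-en-1-yl 3-methylbut-2-enoate | COc1ccc(O)c2c1C(=O)C=C([C@H](CC=C(C)C)OC(=O)C=C(C)C)C2=O | target

**Totals**
Total step count: 4. Longest linear sequence: 4 steps (1 → 2 → 4 → 7 → 9).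

**Three steps most likely to fail**

Step 4 (the proposed new C–H acyloxylation). It may fail by β-hydride loss from C2′ to the dienylquinone, by low enantioselectivity or Pd(0) re-ionisation of the product, or by Pd being trapped in the peri-hydroxyquinone chelate. The fallback uses known chemistry, sets out from 4 and comes back at 9. Dithionite reduction of 4 gives the leuco triol 2-bromo-5-methoxynaphthalene-1,4,8-triol F1. This is silylated directly (TBSCl, imidazole, DMF) to [(2-bromo-5-methoxynaphthalene-1,4,8-triyl)tris(oxy)]tris[tert-butyl(dimethyl)silane] F2. Bromine–lithium exchange (t-BuLi, THF, −78 °C) and acylation with N-methoxy-N,4-dimethylpent-3-enamide give the ketone 1-{1,4,8-tris[(tert-butyldimethylsilyl)oxy]-5-methoxynaphthalen-2-yl}-4-methylpent-3-en-1-one F3. Reduction with (R)-Me-CBS/BH3·SMe2 sets the carbinol (1S)-1-{1,4,8-tris[(tert-butyldimethylsilyl)oxy]-5-methoxynaphthalen-2-yl}-4-methylpent-3-en-1-ol F4. TBAF/AcOH frees the leuco compound 2-[(1S)-1-hydroxy-4-methylpent-3-en-1-yl]-5-methoxynaphthalene-1,4,8-triol F5, which air-oxidises to the quinone alcohol 8-hydroxy-2-[(1S)-1-hydroxy-4-methylpent-3-en-1-yl]-5-methoxynaphthalene-1,4-dione F6. Steglich esterification with 8 (DCC, DMAP, CH2Cl2, 0 °C), selective for the side-chain hydroxyl over the chelated phenol, gives 9. Here the stereocentre is set in the reduction, not in the C–O step.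

Step 3 (Negishi coupling on a free hydroxy-bromoquinone). The quinone may oxidise the organozinc or Pd(0) (homocoupling, reduction), or the acidic OH may quench 6. The fallback masks the quinone, sets out from 4 and comes back at 7. Reductive acetylation (Zn, Ac2O, NaOAc) gives 2-bromo-5-methoxynaphthalene-1,4,8-triyl triacetate F7. Negishi coupling of this ordinary aryl bromide with 6 (Pd(OAc)2/SPhos, THF, rt) gives 5-methoxy-2-(4-methylpent-3-en-1-yl)naphthalene-1,4,8-triyl triacetate F8. Methanolysis (K2CO3, MeOH, 0 °C) releases the leuco compound 5-methoxy-2-(4-methylpent-3-en-1-yl)naphthalene-1,4,8-triol F9, which air-oxidises to 7.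

Step 2 (regiochemistry of bromination). The regioisomeric bromide or ring bromination may compete; the regiochemistry rests on analogy with juglone. The fallback avoids halogen and uses the innate regiochemistry of radical addition; it sets out from 1, bypasses 4 and step 3, and comes back at 7. Mono-protection of 1 (MOMCl, i-Pr2NEt, CH2Cl2) gives 5-hydroxy-8-(methoxymethoxy)naphthalene-1,4-dione F10. The nucleophilic homoprenyl radical (from 5-methylhex-4-enoic acid, AgNO3 cat., (NH4)2S2O8, MeCN/H2O) adds β to the hydrogen-bond-activated carbonyl, that is next to the carbonyl peri to the MOM ether, giving 5-hydroxy-8-(methoxymethoxy)-2-(4-methylpent-3-en-1-yl)naphthalene-1,4-dione F11. Methylation of the free hydroxyl (MeI, Ag2O) gives 5-methoxy-8-(methoxymethoxy)-2-(4-methylpent-3-en-1-yl)naphthalene-1,4-dione F12. MOM removal (cat. HCl, MeOH, 0 °C) gives 7.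

**Further compounds**
F1 | step 4 | 2-bromo-5-methoxynaphthalene-1,4,8-triol | COc1ccc(O)c2c(O)c(Br)cc(O)c12
F2 | step 4 | [(2-bromo-5-methoxynaphthalene-1,4,8-triyl)tris(oxy)]tris[tert-butyl(dimethyl)silane] | COc1ccc(O[Si](C)(C)C(C)(C)C)c2c(O[Si](C)(C)C(C)(C)C)c(Br)cc(O[Si](C)(C)C(C)(C)C)c12
F3 | step 4 | 1-{1,4,8-tris[(tert-butyldimethylsilyl)oxy]-5-methoxynaphthalen-2-yl}-4-methylpent-3-en-1-one | COc1ccc(O[Si](C)(C)C(C)(C)C)c2c(O[Si](C)(C)C(C)(C)C)c(C(=O)CC=C(C)C)cc(O[Si](C)(C)C(C)(C)C)c12
F4 | step 4 | (1S)-1-{1,4,8-tris[(tert-butyldimethylsilyl)oxy]-5-methoxynaphthalen-2-yl}-4-methylpent-3-en-1-ol | COc1ccc(O[Si](C)(C)C(C)(C)C)c2c(O[Si](C)(C)C(C)(C)C)c([C@H](CC=C(C)C)O)cc(O[Si](C)(C)C(C)(C)C)c12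
F5 | step 4 | 2-[(1S)-1-hydroxy-4-methylpent-3-en-1-yl]-5-methoxynaphthalene-1,4,8-triol | COc1ccc(O)c2c(O)c([C@H](CC=C(C)C)O)cc(O)c12
F6 | step 4 | 8-hydroxy-2-[(1S)-1-hydroxy-4-methylpent-3-en-1-yl]-5-methoxynaphthalene-1,4-dione | COc1ccc(O)c2c1C(=O)C=C([C@H](CC=C(C)C)O)C2=O
F7 | step 3 | 2-bromo-5-methoxynaphthalene-1,4,8-triyl triacetate | COc1ccc(OC(C)=O)c2c(OC(C)=O)c(Br)cc(OC(C)=O)c12
F8 | step 3 | 5-methoxy-2-(4-methylpent-3-en-1-yl)naphthalene-1,4,8-triyl triacetate | COc1ccc(OC(C)=O)c2c(OC(C)=O)c(CCC=C(C)C)cc(OC(C)=O)c12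
F9 | step 3 | 5-methoxy-2-(4-methylpent-3-en-1-yl)naphthalene-1,4,8-triol | COc1ccc(O)c2c(O)c(CCC=C(C)C)cc(O)c12
F10 | step 2 | 5-hydroxy-8-(methoxymethoxy)naphthalene-1,4-dione | COCOc1ccc(O)c2c1C(=O)C=CC2=O
F11 | step 2 | 5-hydroxy-8-(methoxymethoxy)-2-(4-methylpent-3-en-1-yl)naphthalene-1,4-dione | COCOc1ccc(O)c2c1C(=O)C(CCC=C(C)C)=CC2=O
F12 | step 2 | 5-methoxy-8-(methoxymethoxy)-2-(4-methylpent-3-en-1-yl)naphthalene-1,4-dione | COCOc1ccc(OC)c2c1C(=O)C(CCC=C(C)C)=CC2=O
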